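**Plan**

- Numbering: the chain runs from C1 (carbinol carbon on ring B, the 3,5-dihydroxy-4-aryloxyphenyl ring) to C14 (benzylic CH2 on ring A, the resorcinol ring). CIP analysis of the given SMILES gives (R) at C1 and Z at C8=C9.
- Retrosynthetic cuts, in order: C5–C6 of the macrocycle; C1–C2 (Weinreb ketone synthesis); C14–ring A (B-alkyl Suzuki–Miyaura); C8=C9 (Wittig); the O–ring A bond of the diaryl ether (Ullmann).
- Enabling feature: C5–C6 lies in the unbranched, heteroatom-free C2–C7 methylene run between carbinol C1 and the Z alkene C8=C9. C5 is the end carbon of a but-3-enyl group on C1, so anti-Markovnikov hydroboration makes it a primary alkylborane. C6 is a primary homoallylic carbon that can carry bromide. An sp3–sp3 coupling can therefore close the 22-membered ring and leave no helper group to remove.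
- Forward order: rings A and B are joined as the diaryl ether; the C6–C14 arm with the Z alkene goes onto ring A; the C1–C5 arm goes onto ring B; the 22-membered ring closes last at C5–C6; the three MOM ethers are then removed.
- Stereochemistry: the Z alkene comes from a lithium-free Wittig reaction of a non-stabilised ylide; (R)-C1 comes from a Corey–Bakshi–Shibata reduction of the aryl ketone with the (S)-oxazaborolidine.

Key step: step 13

**Route**

Step 1
Reactants: 1 methyl gallate (methyl 3,4,5-trihydroxybenzoate)
Product: 2 methyl 4-(benzyloxy)-3,5-dihydroxybenzoate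
Conditions: BnBr (1.05 equiv), KHCO3 (1.1 equiv), KI (cat.), DMF, rt
Reagents that add atoms: benzyl bromide, BrCc1ccccc1
Why: The 4-OH, para to the ester, is the most acidic of the three phenols, so one equivalent of weak base should give the 4-phenoxide and a selective Williamson etherification at that oxygen.

Step 2
Reactants: 2 methyl 4-(benzyloxy)-3,5-dihydroxybenzoate
Product: 3 methyl 4-(benzyloxy)-3,5-bis(methoxymethoxy)benzoate
Conditions: MOMCl (2.5 equiv), i-Pr2NEt (3 equiv), CH2Cl2, 0 °C to rt
Reagents that add atoms: chloromethyl methyl ether, COCCl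
Why: Acetal protection of the two remaining phenols by O-alkylation with an α-chloro ether should be routine and gives groups that survive base, organometallics and palladium catalysis.

Step 3
Reactants: 3 methyl 4-(benzyloxy)-3,5-bis(methoxymethoxy)benzoate
Product: 4 methyl 4-hydroxy-3,5-bis(methoxymethoxy)benzoate
Conditions: H2 (1 atm), Pd/C, EtOAc, rt
Reagents that add atoms: none
Why: Hydrogenolysis of the benzyl ether under neutral conditions should free the 4-OH alone, since the MOM acetals and the ester are inert to it.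

Step 4
Reactants: 5 3,5-dibromophenol
Product: 6 1,3-dibromo-5-(methoxymethoxy)benzene
Conditions: MOMCl (1.3 equiv), i-Pr2NEt (1.5 equiv), CH2Cl2, 0 °C to rt
Reagents that add atoms: chloromethyl methyl ether, COCCl
Why: Acetal protection of the ring-A phenol should proceed as in step 2 and leaves two equivalent C–Br bonds for the two later couplings.

Step 5
Reactants: 4 methyl 4-hydroxy-3,5-bis(methoxymethoxy)benzoate; 6 1,3-dibromo-5-(methoxymethoxy)benzene
Product: 7 methyl 4-[3-bromo-5-(methoxymethoxy)phenoxy]-3,5-bis(methoxymethoxy)benzoate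
Conditions: 6 (3 equiv), CuI (10 mol%), picolinic acid (20 mol%), K3PO4 (2 equiv), DMSO, 90 °C
Reagents that add atoms: none
Why: Ullmann-type copper-catalysed C–O coupling with a picolinate ligand is suited to phenols flanked by two ortho substituents, and the excess of the symmetric dibromide should hold the reaction at mono-arylation.

Step 6
Reactants: 8 (3-bromopropoxy)(tert-butyl)dimethylsilane
Product: 9 [3-(tert-butyldimethylsilyloxy)propyl]triphenylphosphonium bromide
Conditions: PPh3 (1.1 equiv), MeCN, reflux
Reagents that add atoms: triphenylphosphine, c1ccc(cc1)P(c1ccccc1)c1ccccc1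
Why: SN2 quaternisation of triphenylphosphine by a primary bromide should give the phosphonium salt directly.

Step 7
Reactants: 9 [3-(tert-butyldimethylsilyloxy)propyl]triphenylphosphonium bromide; 10 hex-5-enal
Product: 12 (Z)-tert-butyl(nona-3,8-dien-1-yloxy)dimethylsilane, via phosphonium ylide 11 (not isolated)
Conditions: NaN(SiMe3)2 (1.05 equiv), THF, −78 °C; then 10, −78 °C to rt
Reagents that add atoms: none
Why: A Wittig reaction of a non-stabilised ylide under lithium-free conditions should pass through the kinetically favoured cis-oxaphosphetane and so set the C8=C9 alkene as Z.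

Step 8
Reactants: 12 (Z)-tert-butyl(nona-3,8-dien-1-yloxy)dimethylsilane; 7 methyl 4-[3-bromo-5-(methoxymethoxy)phenoxy]-3,5-bis(methoxymethoxy)benzoate
Product: 14 methyl 4-{3-[(Z)-9-(tert-butyldimethylsilyloxy)non-6-en-1-yl]-5-(methoxymethoxy)phenoxy}-3,5-bis(methoxymethoxy)benzoate, via B-alkyl-9-BBN 13 (not isolated)
Conditions: 12 (1.3 equiv), 9-BBN (1.25 equiv), THF, 0 °C to rt; then 7, Pd(dppf)Cl2 (5 mol%), aq. K3PO4 (3 equiv), DMF, 60 °C
Reagents that add atoms: 9-borabicyclo[3.3.1]nonane, B1C2CCCC1CCC2 (its atoms stand in 13 only)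
Why: 9-BBN should hydroborate the monosubstituted terminal alkene of 12 anti-Markovnikov and leave the Z-disubstituted alkene alone, and the resulting primary alkylborane should couple with the unhindered aryl bromide of 7 in a B-alkyl Suzuki–Miyaura reaction that tolerates the ester, the acetals and the silyl ether.

Step 9
Reactants: 14 methyl 4-{3-[(Z)-9-(tert-butyldimethylsilyloxy)non-6-en-1-yl]-5-(methoxymethoxy)phenoxy}-3,5-bis(methoxymethoxy)benzoate
Product: 15 methyl 4-{3-[(Z)-9-hydroxynon-6-en-1-yl]-5-(methoxymethoxy)phenoxy}-3,5-bis(methoxymethoxy)benzoate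
Conditions: TBAF (1.2 equiv), AcOH (1.2 equiv), THF, 0 °C to rt
Reagents that add atoms: none
Why: Fluoride-induced cleavage of the primary silyl ether, buffered with acetic acid, should free the C6 alcohol without touching the methyl ester or the acetals.

Step 10
Reactants: 15 methyl 4-{3-[(Z)-9-hydroxynon-6-en-1-yl]-5-(methoxymethoxy)phenoxy}-3,5-bis(methoxymethoxy)benzoate
Product: 16 methyl 4-{3-[(Z)-9-bromonon-6-en-1-yl]-5-(methoxymethoxy)phenoxy}-3,5-bis(methoxymethoxy)benzoate
Conditions: CBr4 (1.3 equiv), PPh3 (1.4 equiv), CH2Cl2, 0 °C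
Reagents that add atoms: carbon tetrabromide, BrC(Br)(Br)Br
Why: The Appel reaction should turn the primary homoallylic alcohol into the bromide by SN2 displacement of an oxyphosphonium group under near-neutral conditions, without moving the alkene.

Step 11
Reactants: 16 methyl 4-{3-[(Z)-9-bromonon-6-en-1-yl]-5-(methoxymethoxy)phenoxy}-3,5-bis(methoxymethoxy)benzoate; 17 but-3-enylmagnesium bromide
Product: 19 1-(4-{3-[(Z)-9-bromonon-6-en-1-yl]-5-(methoxymethoxy)phenoxy}-3,5-bis(methoxymethoxy)phenyl)pent-4-en-1-one, via Weinreb amide 18 (not isolated)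
Conditions: MeNHOMe·HCl (1.5 equiv), i-PrMgCl (3.0 equiv), THF, −20 °C; then 17 (2.5 equiv), −20 to 0 °C; aq. NH4Cl
Reagents that add atoms: N,O-dimethylhydroxylamine hydrochloride, CNOC.Cl (its atoms stand in 18 only)
Why: In this one-pot Weinreb ketone synthesis the magnesium amide of N,O-dimethylhydroxylamine should convert the ester into amide 18, whose chelated tetrahedral adduct with the Grignard reagent stops at the ketone stage, while the primary alkyl bromide is inert to Grignard reagents at or below 0 °C in the absence of a transition metal.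

Step 12
Reactants: 19 1-(4-{3-[(Z)-9-bromonon-6-en-1-yl]-5-(methoxymethoxy)phenoxy}-3,5-bis(methoxymethoxy)phenyl)pent-4-en-1-one
Product: 20 (R)-1-(4-{3-[(Z)-9-bromonon-6-en-1-yl]-5-(methoxymethoxy)phenoxy}-3,5-bis(methoxymethoxy)phenyl)pent-4-en-1-ol
Conditions: (S)-2-methyl-CBS-oxazaborolidine (20 mol%), catecholborane (1.8 equiv), toluene, −78 °C
Reagents that add atoms: none
Why: In this Corey–Bakshi–Shibata reduction the aryl group acts as the large and the butenyl chain as the small substituent, so the (S)-oxazaborolidine should deliver hydride to the Si face and give the (R)-carbinol, and catecholborane is chosen because it does not hydroborate the two alkenes at this temperature.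

Step 13
Reactants: 20 (R)-1-(4-{3-[(Z)-9-bromonon-6-en-1-yl]-5-(methoxymethoxy)phenoxy}-3,5-bis(methoxymethoxy)phenyl)pent-4-en-1-ol
Product: 22 the (R,Z)-configured 22-membered macrocycle with the three phenols as MOM ethers (tris-MOM ether of the target), via B-alkyl-9-BBN borinate 21 (not isolated)
Conditions: 9-BBN (2.2 equiv), THF, 0 °C to rt; then slow addition (12 h) to Pd(OAc)2 (20 mol%), PCy3 (40 mol%), K3PO4·H2O (3 equiv), THF, rt to 40 °C, 2 mM
Reagents that add atoms: 9-borabicyclo[3.3.1]nonane, B1C2CCCC1CCC2 (its atoms stand in 21 only)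
Why: Proposed new method: 9-BBN should add anti-Markovnikov to the monosubstituted C4=C5 alkene, far faster than to the Z-disubstituted C8=C9 alkene, putting boron on C5 (the free hydroxyl is only capped as its borinate); zerovalent palladium carrying PCy3 then inserts into the primary C6–Br bond by an SN2-type oxidative addition, the hydroxide-activated C5 borate transmetalates to the same palladium centre, and reductive elimination forms the C5–C6 bond. The closest known reaction types are the room-temperature alkyl–alkyl Suzuki–Miyaura coupling of primary alkyl bromides that carry β-hydrogens with B-alkyl-9-BBN reagents, and macrocyclising B-alkyl Suzuki–Miyaura couplings onto alkenyl iodides; what is new is their combination in a ring closure between two sp3 carbons. The 22-membered ring closes end to end: intramolecular transmetalation gives a 23-membered dialkylpalladacycle, which contracts by reductive elimination. No stereocentre is formed; C1 is remote from the reacting carbons and the Z geometry of C8=C9 is kept as long as no palladium hydride arises. The step needs cyclisation to beat oligomerisation, which slow addition to a low stationary concentration and the bent diaryl ether hinge should secure, and it needs transmetalation to beat β-hydride elimination of the homoallylic alkylpalladium towards a 1,3-diene, for which the bulky, electron-rich PCy3 ligand is chosen.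

Step 14
Reactants: 22 tris-MOM ether of the target
Product: 24 CNP0316989.2, the (R,Z)-macrocyclic triphenol carbinol, via tetrakis(trimethylsilyl) ether 23 (not isolated)
Conditions: TMSOTf (8 equiv), 2,2'-bipyridyl (12 equiv), MeCN, 0 °C to rt; then H2O/THF, rt
Reagents that add atoms: trimethylsilyl trifluoromethanesulfonate, C[Si](C)(C)OS(=O)(=O)C(F)(F)F (its silyl groups stand in 23 only)
Why: The silyl triflate–bipyridyl pair should convert the three aryl MOM acetals into aryl silyl ethers under buffered, non-protic conditions, so that the benzylic carbinol (silylated in passing) is not ionised, and water should then hydrolyse all four O–Si bonds.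

**Compound list**

1 | methyl gallate | COC(=O)c1cc(O)c(O)c(O)c1 | starting material
2 | methyl 4-(benzyloxy)-3,5-dihydroxybenzoate | COC(=O)c1cc(O)c(OCc2ccccc2)c(O)c1 | intermediate
3 | methyl 4-(benzyloxy)-3,5-bis(methoxymethoxy)benzoate | COC(=O)c1cc(OCOC)c(OCc2ccccc2)c(OCOC)c1 | intermediate
4 | methyl 4-hydroxy-3,5-bis(methoxymethoxy)benzoate | COC(=O)c1cc(OCOC)c(O)c(OCOC)c1 | intermediate
5 | 3,5-dibromophenol | Oc1cc(Br)cc(Br)c1 | starting material
6 | 1,3-dibromo-5-(methoxymethoxy)benzene | COCOc1cc(Br)cc(Br)c1 | intermediate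
7 | methyl 4-[3-bromo-5-(methoxymethoxy)phenoxy]-3,5-bis(methoxymethoxy)benzoate | COC(=O)c1cc(OCOC)c(Oc2cc(Br)cc(OCOC)c2)c(OCOC)c1 | intermediate
8 | (3-bromopropoxy)(tert-butyl)dimethylsilane | CC(C)(C)[Si](C)(C)OCCCBr | starting material
9 | [3-(tert-butyldimethylsilyloxy)propyl]triphenylphosphonium bromide | CC(C)(C)[Si](C)(C)OCCC[P+](c1ccccc1)(c1ccccc1)c1ccccc1.[Br-] | intermediate
10 | hex-5-enal | C=CCCCC=O | starting material
11 | [3-(tert-butyldimethylsilyloxy)propylidene]triphenylphosphorane (ylide) | CC(C)(C)[Si](C)(C)OCCC=P(c1ccccc1)(c1ccccc1)c1ccccc1 | intermediate (not isolated)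
12 | (Z)-tert-butyl(nona-3,8-dien-1-yloxy)dimethylsilane | CC(C)(C)[Si](C)(C)OCC/C=C\CCCC=C | intermediate
13 | 9-[(Z)-9-(tert-butyldimethylsilyloxy)non-6-en-1-yl]-9-borabicyclo[3.3.1]nonane | CC(C)(C)[Si](C)(C)OCC/C=C\CCCCCB1C2CCCC1CCC2 | intermediate (not isolated)
14 | methyl 4-{3-[(Z)-9-(tert-butyldimethylsilyloxy)non-6-en-1-yl]-5-(methoxymethoxy)phenoxy}-3,5-bis(methoxymethoxy)benzoate | COC(=O)c1cc(OCOC)c(Oc2cc(CCCCC/C=C\CCO[Si](C)(C)C(C)(C)C)cc(OCOC)c2)c(OCOC)c1 | intermediate
15 | methyl 4-{3-[(Z)-9-hydroxynon-6-en-1-yl]-5-(methoxymethoxy)phenoxy}-3,5-bis(methoxymethoxy)benzoate | COC(=O)c1cc(OCOC)c(Oc2cc(CCCCC/C=C\CCO)cc(OCOC)c2)c(OCOC)c1 | intermediate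
16 | methyl 4-{3-[(Z)-9-bromonon-6-en-1-yl]-5-(methoxymethoxy)phenoxy}-3,5-bis(methoxymethoxy)benzoate | COC(=O)c1cc(OCOC)c(Oc2cc(CCCCC/C=C\CCBr)cc(OCOC)c2)c(OCOC)c1 | intermediate
17 | but-3-enylmagnesium bromide | C=CCC[Mg]Br | starting material
18 | 4-{3-[(Z)-9-bromonon-6-en-1-yl]-5-(methoxymethoxy)phenoxy}-N-methoxy-3,5-bis(methoxymethoxy)-N-methylbenzamide | CON(C)C(=O)c1cc(OCOC)c(Oc2cc(CCCCC/C=C\CCBr)cc(OCOC)c2)c(OCOC)c1 | intermediate (not isolated)
19 | 1-(4-{3-[(Z)-9-bromonon-6-en-1-yl]-5-(methoxymethoxy)phenoxy}-3,5-bis(methoxymethoxy)phenyl)pent-4-en-1-one | C=CCCC(=O)c1cc(OCOC)c(Oc2cc(CCCCC/C=C\CCBr)cc(OCOC)c2)c(OCOC)c1 | intermediate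
20 | (R)-1-(4-{3-[(Z)-9-bromonon-6-en-1-yl]-5-(methoxymethoxy)phenoxy}-3,5-bis(methoxymethoxy)phenyl)pent-4-en-1-ol | O[C@H](CCC=C)c1cc(OCOC)c(Oc2cc(CCCCC/C=C\CCBr)cc(OCOC)c2)c(OCOC)c1 | intermediate
21 | (R)-configured O-(9-BBN) borinate of 20 carrying a 9-BBN group on C5 | B1(C2CCCC1CCC2)O[C@H](CCCCB1C2CCCC1CCC2)c1cc(OCOC)c(Oc2cc(CCCCC/C=C\CCBr)cc(OCOC)c2)c(OCOC)c1 | intermediate (not isolated)
22 | tris-MOM ether of the target: (R,Z)-22-membered macrocycle, ring-B and ring-A phenols as methoxymethyl ethers, free C1 carbinol | COCOc1cc2cc(c1)Oc1c(OCOC)cc(cc1OCOC)[C@H](O)CCCCCC/C=C\CCCCC2 | intermediate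
23 | tetrakis(trimethylsilyl) ether of the target (three aryl O–Si, one C1 O–Si) | C[Si](C)(C)Oc1cc2cc(c1)Oc1c(O[Si](C)(C)C)cc(cc1O[Si](C)(C)C)[C@H](O[Si](C)(C)C)CCCCCC/C=C\CCCCC2 | intermediate (not isolated)
24 | CNP0316989.2, (R,Z)-macrocyclic diaryl ether with three phenols and the C1 carbinol | Oc1cc2cc(c1)Oc1c(O)cc(cc1O)[C@H](O)CCCCCC/C=C\CCCCC2 | target

**Step count and risks**

Total steps: 14. Longest linear sequence: 11 steps (steps 1, 2, 3, 5, 8, 9, 10, 11, 12, 13, 14).

Steps most likely to fail:

1. Step 13 (Proposed new method). The ring closure may lose to intermolecular coupling and give oligomers. The homoallylic alkylpalladium may undergo β-hydride elimination to a diene before transmetalation. The alkylborane may be protonated off, or a second hydroboration may reach C8=C9.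
Fallback (known chemistry, polarity reversal at C6), setting out from 20 and coming back at 22: displacement of the bromide of 20 with PhSO2Na (Bu4NI cat., DMF, 50 °C) would give the phenyl sulfone alcohol F1. Silylation (TBSCl, imidazole, DMF) would give the silyl ether F2, which is needed because a free C1 alkoxide would close a tetrahydropyran onto C5 later. Hydroboration–oxidation of the terminal alkene (9-BBN, THF; then NaOH, H2O2) would give the primary C5 alcohol F3, and I2, PPh3 and imidazole in CH2Cl2 would give the primary C5 iodide F4. Slow addition of F4 to LiN(i-Pr)2 in THF/DMPU at −78 to 0 °C at 2 mM should close the ring by alkylation of the sulfone-stabilised C6 carbanion, a well-precedented macrocyclisation type, to give the macrocyclic sulfone F5 as a mixture at C6. Reductive desulfonylation (Mg, MeOH, rt) would give the macrocyclic silyl ether F6, and TBAF in THF would return 22.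

2. Step 5. The phenol flanked by two acetal groups may arylate too slowly. The dibromide may arylate twice. The acetals may suffer at 90 °C in the basic medium.
Fallback, setting out from 6 and coming back at 7: bromine–lithium exchange on one C–Br bond of 6 (n-BuLi, THF, −78 °C), trapping with B(Oi-Pr)3 and a mild aqueous NH4Cl work-up would give [3-bromo-5-(methoxymethoxy)phenyl]boronic acid F7. An oxidative Chan–Lam coupling of F7 with phenol 4 (Cu(OAc)2, pyridine, 4 Å molecular sieves, CH2Cl2, air, rt), a reaction known to accept di-ortho-substituted phenols at room temperature, would return 7.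

3. Step 14. The silyl triflate may ionise the benzylic C1–O bond, which would cause racemisation, elimination towards a styrene or attack on an arene. The two hindered ring-B acetals may cleave incompletely.
Fallback, setting out from 22 and coming back at 24: Dess–Martin oxidation of 22 (NaHCO3, CH2Cl2, rt) would give the macrocyclic aryl ketone tris-MOM ether F8, which has no stereocentre to lose. Acid methanolysis (2 M HCl, MeOH/THF, 40 °C) would give the macrocyclic triphenol ketone F9. Noyori asymmetric transfer hydrogenation with RuCl[(R,R)-TsDPEN](p-cymene) in HCO2H/Et3N at rt, which tolerates free phenols and isolated alkenes, would then set (R)-C1 in the last operation and give 24.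

Further compounds
F1 | step 13 | (R)-1-(4-{3-[(Z)-9-(phenylsulfonyl)non-6-en-1-yl]-5-(methoxymethoxy)phenoxy}-3,5-bis(methoxymethoxy)phenyl)pent-4-en-1-ol | O[C@H](CCC=C)c1cc(OCOC)c(Oc2cc(CCCCC/C=C\CCS(=O)(=O)c3ccccc3)cc(OCOC)c2)c(OCOC)c1
F2 | step 13 | tert-butyldimethylsilyl ether of F1 | CC(C)(C)[Si](C)(C)O[C@H](CCC=C)c1cc(OCOC)c(Oc2cc(CCCCC/C=C\CCS(=O)(=O)c3ccccc3)cc(OCOC)c2)c(OCOC)c1
F3 | step 13 | (R)-5-(tert-butyldimethylsilyloxy)-5-aryl-pentan-1-ol bearing the C6 phenyl sulfone arm | CC(C)(C)[Si](C)(C)O[C@H](CCCCO)c1cc(OCOC)c(Oc2cc(CCCCC/C=C\CCS(=O)(=O)c3ccccc3)cc(OCOC)c2)c(OCOC)c1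
F4 | step 13 | primary C5 iodide corresponding to F3 | CC(C)(C)[Si](C)(C)O[C@H](CCCCI)c1cc(OCOC)c(Oc2cc(CCCCC/C=C\CCS(=O)(=O)c3ccccc3)cc(OCOC)c2)c(OCOC)c1
F5 | step 13 | macrocyclic C6 phenyl sulfone, C1 silyl ether, tris-MOM ether (both C6 epimers) | COCOc1cc2cc(c1)Oc1c(OCOC)cc(cc1OCOC)[C@H](O[Si](C)(C)C(C)(C)C)CCCCC(S(=O)(=O)c1ccccc1)C/C=C\CCCCC2
F6 | step 13 | macrocyclic C1 tert-butyldimethylsilyl ether, tris-MOM ether | COCOc1cc2cc(c1)Oc1c(OCOC)cc(cc1OCOC)[C@H](O[Si](C)(C)C(C)(C)C)CCCCCC/C=C\CCCCC2
F7 | step 5 | [3-bromo-5-(methoxymethoxy)phenyl]boronic acid | COCOc1cc(Br)cc(B(O)O)c1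
F8 | step 14 | macrocyclic aryl ketone, tris-MOM ether | COCOc1cc2cc(c1)Oc1c(OCOC)cc(cc1OCOC)C(=O)CCCCCC/C=C\CCCCC2
F9 | step 14 | macrocyclic triphenol aryl ketone | Oc1cc2cc(c1)Oc1c(O)cc(cc1O)C(=O)CCCCCC/C=C\CCCCC2
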